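**Plan**

- Retrosynthesis: ring A's diosphenol and exocyclic methylene are unmasked last from a C4 ketone (C4=C18 by methylenation, C3 by allylic oxidation, C2–O carried from the start). Ring B is then cut at C5–C6, the side chain at C11=C12, and C9 at C9–C20 and C9–C10.
- Enabling feature: C5 is the α-carbon of the latent C4 carbonyl of ring A, and C6 is a primary carbon next to the C7 oxygen. Ring B (C5–C10) can therefore close by cycloalkylation of a C4/C5 enolate that conjugate addition at C10 has placed regiospecifically. O7 and C11 are 1,3-related across C8, so they can be tied into a temporary γ-lactone whose enolate builds quaternary C9.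
- Forward: (S)-carvone gives the ring-A enone (isopropenyl becomes the C2 oxygen); crotylboration gives the lactone; Mukaiyama–Michael union (C9–C10); C9 methylation; Wittig opening of the lactone with the C12–C16 ylide; ring B closed at C5–C6; ring A oxidised.
- Stereochemistry: C7/C8 from syn-selective asymmetric crotylboration; C9 from methylation anti to the lactone substituents; C10 from addition trans to the carvone-derived C2 stereocentre; C5 from the enforced cis ring fusion; C13 from (S)-β-methyl-γ-butyrolactone.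

Key step: step 15

Remark: positions are given in clerodane numbering (ring A = C1–C5 and C10; ring B = C5–C10; C17 on C8, C18 = exocyclic CH2 on C4, C19 on C5, C20 on C9, chain C11–C16). The enol drawn in the target is taken as the stable diosphenol tautomer of the C2/C3-dione, so the dione is the compound made.

**Route**

Step 1
Reactants: 1 (S)-(+)-carvone
Product: 3 (1S)-4-methyl-5-oxocyclohex-3-en-1-yl acetate, via methoxy hydroperoxide 2 (not isolated)
Conditions: O3, CH2Cl2/MeOH, −78 °C; then Ac2O, Et3N, DMAP (cat.), −78 to 40 °C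
Reagents that add atoms: ozone (O=[O+][O-]); methanol (CO)
Why: Ozone should cleave only the electron-rich isopropenyl alkene beside the electron-poor enone, and acylation of the methoxy hydroperoxide triggers a Criegee rearrangement in which the ring carbon migrates to oxygen with retention, so the carvone stereocentre becomes the C2 carbinol carbon.

Step 2
Reactants: 3 (1S)-4-methyl-5-oxocyclohex-3-en-1-yl acetate
Product: 4 (5S)-5-hydroxy-2-methylcyclohex-2-en-1-one
Conditions: AcCl (0.2 equiv), MeOH, 0 °C to rt
Reagents that add atoms: none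
Why: Acid-catalysed transesterification removes the acetate without the enolate formation that would eliminate the β-acyloxy group and aromatise the ring.

Step 3
Reactants: 4 (5S)-5-hydroxy-2-methylcyclohex-2-en-1-one
Product: 5 (5S)-2-methyl-5-[(triisopropylsilyl)oxy]cyclohex-2-en-1-one
Conditions: iPr3SiOTf, 2,6-lutidine, CH2Cl2, −78 to 0 °C
Reagents that add atoms: triisopropylsilyl triflate (CC(C)[Si](OS(=O)(=O)C(F)(F)F)(C(C)C)C(C)C)
Why: Silyl triflate silylation under non-nucleophilic base protects the β-hydroxy enone without elimination and installs a bulky ether that later directs attack at C10 and outlasts the fluoride of step 15.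

Step 4
Reactants: 6 2-(benzyloxy)acetaldehyde
Product: 8 (2R,3S)-1-(benzyloxy)-3-methylpent-4-en-2-ol, via diisopinocampheylborinate 7 (not isolated)
Conditions: cis-2-butene, n-BuLi, KOtBu, THF, −78 to −45 °C; (+)-Ipc2BOMe, −78 °C; BF3·OEt2; then 6, −78 °C; NaOH, H2O2, rt
Reagents that add atoms: cis-2-butene (C/C=C\C)
Why: In this Brown crotylboration the (Z)-crotylborane reacts through a closed chair transition state, so the Z geometry gives the syn C7/C8 relationship, and the isopinocampheyl groups of the (+)-Ipc2BOMe-derived reagent (from (−)-α-pinene) are the antipode expected to direct attack to the Re face of the aldehyde.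

Step 5
Reactants: 8 (2R,3S)-1-(benzyloxy)-3-methylpent-4-en-2-ol
Product: 10 (3S,4R)-5-(benzyloxy)-3-methylpentane-1,4-diol, via bis(9-BBN) adduct 9 (not isolated)
Conditions: 9-BBN (2.2 equiv), THF, 0 °C to rt; then NaOH, H2O2
Reagents that add atoms: hydrogen peroxide (OO)
Why: Hydroboration–oxidation with a bulky borane places boron, and then oxygen, on the terminal carbon C11 with anti-Markovnikov regioselectivity and leaves both stereocentres untouched.

Step 6
Reactants: 10 (3S,4R)-5-(benzyloxy)-3-methylpentane-1,4-diol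
Product: 12 (4S,5R)-5-[(benzyloxy)methyl]-4-methyloxolan-2-one, via lactol 11 (not isolated)
Conditions: TEMPO (10 mol %), PhI(OAc)2, CH2Cl2, rt
Reagents that add atoms: none
Why: The oxoammonium (TEMPO) oxidation takes the primary alcohol selectively to the aldehyde, which closes with the C7 hydroxyl to the lactol and is oxidised on to the cis-4,5-disubstituted γ-lactone (oxidative lactonisation of a 1,4-diol).

Step 7
Reactants: 13 (S)-4-methyloxolan-2-one
Product: 15 methyl (S)-4-bromo-3-methylbutanoate, via bromo acid 14 (not isolated)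
Conditions: HBr (gas), MeOH, 0 °C to rt
Reagents that add atoms: hydrogen bromide (Br); methanol (CO)
Why: Bromide opens the protonated lactone by SN2 attack at the O–CH2 carbon and Fischer esterification follows, neither event touching the C13 stereocentre.

Step 8
Reactants: 15 methyl (S)-4-bromo-3-methylbutanoate
Product: 16 [(2S)-4-methoxy-2-methyl-4-oxobutyl]triphenylphosphonium bromide
Conditions: PPh3, MeCN, reflux
Reagents that add atoms: triphenylphosphine (c1ccc(cc1)P(c1ccccc1)c1ccccc1)
Why: SN2 quaternisation of the primary bromide gives the Wittig salt, the stereocentre being one carbon away from the reacting centre.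

Step 9
Reactants: 12 (4S,5R)-5-[(benzyloxy)methyl]-4-methyloxolan-2-one; 5 (5S)-2-methyl-5-[(triisopropylsilyl)oxy]cyclohex-2-en-1-one
Product: 19 Mukaiyama–Michael adduct (ring-A enol silyl ether joined at C10 to the lactone α-carbon C9), via lithium enolate 17 (not isolated), via silyl ketene acetal 18 (not isolated)
Conditions: 12, LiN(iPr)2, THF, −78 °C; tBuMe2SiCl, DMPU, −78 °C to rt; concentrate; then 5, tBuMe2SiOTf (10 mol %), CH2Cl2, −78 °C
Reagents that add atoms: tert-butyldimethylsilyl chloride (CC(C)(C)[Si](C)(C)Cl)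
Why: In this Mukaiyama–Michael addition the ketene acetal attacks the β-carbon C10 axially and anti to the C2 silyloxy group (3,5-trans), silyl transfer stores the enolate as the regiodefined C4/C5 enol silyl ether, and the C9 configuration formed here (attack anti to the C8 methyl expected) is erased in step 10.

Step 10
Reactants: 19 Mukaiyama–Michael adduct
Product: 21 C9-methylated lactone, via lithium enolate 20 (not isolated)
Conditions: LiN(iPr)2, THF, −78 to −40 °C; MeI, DMPU, −78 to −20 °C
Reagents that add atoms: iodomethane (CI)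
Why: In this lactone enolate alkylation the C8 methyl and the C7 benzyloxymethyl group shield the same face of the planar enolate, so iodomethane enters anti to both and sets quaternary C9 with C20 trans and ring A cis to the C8 methyl on the lactone.

Step 11
Reactants: 21 C9-methylated lactone
Product: 22 lactol (anomers)
Conditions: iBu2AlH (1.2 equiv), toluene, −78 °C; aqueous potassium sodium tartrate
Reagents that add atoms: none
Why: Partial reduction of the hindered lactone stops at the aluminium hemiacetal at low temperature, while the enol silyl ether keeps the C4 carbonyl masked from the hydride.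

Step 12
Reactants: 22 lactol; 16 [(2S)-4-methoxy-2-methyl-4-oxobutyl]triphenylphosphonium bromide
Product: 25 (Z)-alkene acetate (C11=C12, C7–OAc, C6–OBn), via ylide 23 (not isolated), via potassium alkoxide 24 (not isolated)
Conditions: 16, KN(SiMe3)2, THF, 0 °C; add 22, 0 to 45 °C; then Ac2O, DMAP, 0 °C to rt
Reagents that add atoms: acetic anhydride (CC(=O)OC(C)=O)
Why: The Wittig reaction of the non-stabilised ylide with the open hydroxy-aldehyde form of the lactol (a non-enolisable neopentyl aldehyde) forms the C11=C12 bond and brings in C13 unchanged, and the C7 alkoxide released is acetylated in the same flask.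

Step 13
Reactants: 25 (Z)-alkene acetate
Product: 26 primary alcohol (saturated side chain, C6–OH)
Conditions: H2 (1 atm), 10% Pd/C, EtOAc, rt
Reagents that add atoms: none
Why: Catalytic hydrogenation saturates the disubstituted alkene and hydrogenolyses the benzyl ether, while the tetrasubstituted enol silyl ether is too hindered to be reduced.

Step 14
Reactants: 26 primary alcohol
Product: 27 C6 tosylate
Conditions: TsCl, Et3N, DMAP (cat.), CH2Cl2, 0 °C
Reagents that add atoms: p-toluenesulfonyl chloride (Cc1ccc(cc1)S(=O)(=O)Cl)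
Why: Sulfonylation of the only free (primary) hydroxyl under mild amine base turns C6 into the electrophile without disturbing the enol silyl ether or the neighbouring acetate.

Step 15
Reactants: 27 C6 tosylate
Product: 29 cis-fused decalone (C4 ketone, C2–OSi(iPr)3, C7–OAc), via sulfonium enolate 28 (not isolated)
Conditions: (Me2N)3S+ Me3SiF2− (1.1 equiv), THF, −78 to 0 °C; pH 7 phosphate buffer
Reagents that add atoms: none
Why: Fluoride removes the tert-butyldimethylsilyl group from the enol ether to give the regiodefined tetrasubstituted C4/C5 enolate 28 (its position was fixed by the conjugate addition of step 9), which displaces the primary C6 tosylate by intramolecular SN2 attack and so forms the C5–C6 bond and the C5 quaternary centre. The closest known reaction type is the regiospecific C-alkylation of fluoride-generated enolates from enol silyl ethers, used here as a cycloalkylation of the kind that gives cis-fused angular-methyl decalones. Ring B closes in the 6-(enolexo)-exo-tet mode. C5 is controlled by C10: A(1,2) strain with the C5 methyl holds the C10–C9 bond pseudo-axial, the four-atom tether can reach only the syn face, and attack there gives the cis fusion with C19 cis to H-10. The step needs C- over O-alkylation (O-attack would give a strained eight-membered enol ether), the C5 and not the C3 enolate (secured by the enol silyl ether), and desilylation of the enol ether in the presence of the triisopropylsilyl ether (enol silyl ethers are cleaved far faster); the buffered quench prevents β-elimination of the C2 silyloxy group.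

Step 16
Reactants: 29 cis-fused decalone
Product: 30 C4 exo-methylene compound
Conditions: Zn, CH2Br2, TiCl4, THF, 0 °C (reagent aged); add 29, CH2Cl2, rt
Reagents that add atoms: dibromomethane (BrCBr)
Why: The Takai–Lombardo methylenation uses a non-basic gem-dimetallic reagent that converts the hindered, enolisable C4 ketone into C4=C18 without β-elimination of the silyloxy group and without attack on the acetate or the methyl ester.

Step 17
Reactants: 30 C4 exo-methylene compound
Product: 31 C3 allylic alcohol (C3 epimers)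
Conditions: SeO2 (0.5 equiv), t-BuOOH, CH2Cl2, rt
Reagents that add atoms: selenium dioxide (O=[Se]=O); tert-butyl hydroperoxide (CC(C)(C)OO)
Why: The selenium dioxide allylic oxidation (ene reaction followed by 2,3-sigmatropic shift) can only strike C3, because the other allylic carbon C5 is quaternary, and it returns the alkene to the exocyclic position; the C3 configuration is irrelevant since the carbinol is oxidised in step 19.

Step 18
Reactants: 31 C3 allylic alcohol
Product: 32 C2,C3-diol
Conditions: Bu4NF, AcOH, THF, rt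
Reagents that add atoms: none
Why: Buffered fluoride desilylation frees the C2 hydroxyl while the acetic acid suppresses acetate migration and ester cleavage.

Step 19
Reactants: 32 C2,C3-diol
Product: 34 target CNP0180040.1, via C2,C3-dione 33 (not isolated)
Conditions: (COCl)2, DMSO, CH2Cl2, −78 °C; Et3N, −78 to 0 °C
Reagents that add atoms: none
Why: Double Swern oxidation gives the 1,2-dione, which can enolise only toward C1 because C4 is already sp2, so the amine-mediated tautomerisation delivers the C1=C2(OH)–C3=O diosphenol of the target.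

**Compound list**

1 | (S)-(+)-carvone, (5S)-2-methyl-5-(prop-1-en-2-yl)cyclohex-2-en-1-one | CC(=C)[C@H]1CC=C(C)C(=O)C1 | starting material
2 | (5S)-5-(1-hydroperoxy-1-methoxyethyl)-2-methylcyclohex-2-en-1-one (both epimers at the peroxy carbon) | CC(OC)(OO)[C@H]1CC=C(C)C(=O)C1 | intermediate
3 | (1S)-4-methyl-5-oxocyclohex-3-en-1-yl acetate | CC(=O)O[C@H]1CC=C(C)C(=O)C1 | intermediate
4 | (5S)-5-hydroxy-2-methylcyclohex-2-en-1-one | O[C@H]1CC=C(C)C(=O)C1 | intermediate
5 | (5S)-2-methyl-5-[(triisopropylsilyl)oxy]cyclohex-2-en-1-one | CC(C)[Si](O[C@H]1CC=C(C)C(=O)C1)(C(C)C)C(C)C | intermediate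
6 | 2-(benzyloxy)acetaldehyde | O=CCOCc1ccccc1 | starting material
7 | diisopinocampheylborinate ester of 8 | C=C[C@H](C)[C@@H](OB([C@H]1C[C@H]2C[C@@H]([C@@H]1C)C2(C)C)[C@H]1C[C@H]2C[C@@H]([C@@H]1C)C2(C)C)COCc1ccccc1 | intermediate
8 | (2R,3S)-1-(benzyloxy)-3-methylpent-4-en-2-ol (syn) | C=C[C@H](C)[C@@H](O)COCc1ccccc1 | intermediate
9 | O,C-bis(9-borabicyclo[3.3.1]nonan-9-yl) adduct of 8 | C(C[C@H](C)[C@@H](OB1C2CCCC1CCC2)COCc1ccccc1)B1C2CCCC1CCC2 | intermediate
10 | (3S,4R)-5-(benzyloxy)-3-methylpentane-1,4-diol | OCC[C@H](C)[C@@H](O)COCc1ccccc1 | intermediate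
11 | (4S,5R)-5-[(benzyloxy)methyl]-4-methyloxolan-2-ol (anomers) | OC1C[C@H](C)[C@H](COCc2ccccc2)O1 | intermediate
12 | (4S,5R)-5-[(benzyloxy)methyl]-4-methyloxolan-2-one (cis-4,5) | O=C1C[C@H](C)[C@H](COCc2ccccc2)O1 | intermediate
13 | (S)-4-methyloxolan-2-one, (S)-β-methyl-γ-butyrolactone | O=C1C[C@H](C)CO1 | starting material
14 | (S)-4-bromo-3-methylbutanoic acid | OC(=O)C[C@H](C)CBr | intermediate
15 | methyl (S)-4-bromo-3-methylbutanoate | COC(=O)C[C@H](C)CBr | intermediate
16 | [(2S)-4-methoxy-2-methyl-4-oxobutyl]triphenylphosphonium bromide | COC(=O)C[C@H](C)C[P+](c1ccccc1)(c1ccccc1)c1ccccc1.[Br-] | intermediate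
17 | lithium enolate of lactone 12 | [Li+].[O-]C1=C[C@H](C)[C@H](COCc2ccccc2)O1 | intermediate
18 | tert-butyldimethylsilyl ketene acetal of lactone 12 | CC(C)(C)[Si](C)(C)OC1=C[C@H](C)[C@H](COCc2ccccc2)O1 | intermediate
19 | Mukaiyama–Michael adduct: cis-4,5-lactone 12 carrying on its α-carbon (C9, H) the 3-(tert-butyldimethylsilyloxy)-2-methyl-5-(triisopropylsilyloxy)cyclohex-2-en-1-yl group; C10 trans to C2–O; C9 epimer with ring A trans to the C8 methyl drawn | CC1=C(O[Si](C)(C)C(C)(C)C)C[C@@H](O[Si](C(C)C)(C(C)C)C(C)C)C[C@@H]1[C@@H]2C(=O)O[C@@H](COCc3ccccc3)[C@H]2C | intermediate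
20 | lithium enolate of lactone 19 | [Li+].CC1=C(O[Si](C)(C)C(C)(C)C)C[C@@H](O[Si](C(C)C)(C(C)C)C(C)C)C[C@@H]1C2=C([O-])O[C@@H](COCc3ccccc3)[C@H]2C | intermediate
21 | C9-methylated lactone: as 19 with the C20 methyl on the lactone α-carbon, trans to the C8 methyl (ring A cis to it) | CC1=C(O[Si](C)(C)C(C)(C)C)C[C@@H](O[Si](C(C)C)(C(C)C)C(C)C)C[C@@H]1[C@@]2(C)C(=O)O[C@@H](COCc3ccccc3)[C@H]2C | intermediate
22 | lactol of 21 (anomers at C11) | CC1=C(O[Si](C)(C)C(C)(C)C)C[C@@H](O[Si](C(C)C)(C(C)C)C(C)C)C[C@@H]1[C@@]2(C)C(O)O[C@@H](COCc3ccccc3)[C@H]2C | intermediate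
23 | ylide, methyl (3S)-3-methyl-4-(triphenylphosphoranylidene)butanoate | COC(=O)C[C@H](C)C=P(c1ccccc1)(c1ccccc1)c1ccccc1 | intermediate
24 | potassium C7-alkoxide of the (Z)-C11=C12 alkenol | [K+].CC1=C(O[Si](C)(C)C(C)(C)C)C[C@@H](O[Si](C(C)C)(C(C)C)C(C)C)C[C@@H]1[C@@](C)(/C=C\[C@@H](C)CC(=O)OC)[C@H](C)[C@@H]([O-])COCc1ccccc1 | intermediate
25 | (Z)-alkene acetate: ring-A enol silyl ether bearing at C10 the chain C9(Me)(CH=CH–CH(Me)CH2CO2Me)–C8H(Me)–C7H(OAc)–CH2OBn | CC1=C(O[Si](C)(C)C(C)(C)C)C[C@@H](O[Si](C(C)C)(C(C)C)C(C)C)C[C@@H]1[C@@](C)(/C=C\[C@@H](C)CC(=O)OC)[C@H](C)[C@@H](OC(C)=O)COCc1ccccc1 | intermediate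
26 | primary alcohol: saturated C11–C15 chain, C7–OAc, C6–OH | CC1=C(O[Si](C)(C)C(C)(C)C)C[C@@H](O[Si](C(C)C)(C(C)C)C(C)C)C[C@@H]1[C@@](C)(CC[C@@H](C)CC(=O)OC)[C@H](C)[C@@H](OC(C)=O)CO | intermediate
27 | C6 tosylate of 26 | CC1=C(O[Si](C)(C)C(C)(C)C)C[C@@H](O[Si](C(C)C)(C(C)C)C(C)C)C[C@@H]1[C@@](C)(CC[C@@H](C)CC(=O)OC)[C@H](C)[C@@H](OC(C)=O)COS(=O)(=O)c1ccc(C)cc1 | intermediate
28 | tris(dimethylamino)sulfonium C4/C5 enolate of the tosylate | CN(C)[S+](N(C)C)N(C)C.CC1=C([O-])C[C@@H](O[Si](C(C)C)(C(C)C)C(C)C)C[C@@H]1[C@@](C)(CC[C@@H](C)CC(=O)OC)[C@H](C)[C@@H](OC(C)=O)COS(=O)(=O)c1ccc(C)cc1 | intermediate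
29 | cis-fused decalone: C4 ketone, C2–OSi(iPr)3 (trans to C9 on ring A), C7–OAc, H-10 and C19 cis | O=C1C[C@@H](O[Si](C(C)C)(C(C)C)C(C)C)C[C@@H]2[C@@](C)(CC[C@@H](C)CC(=O)OC)[C@H](C)[C@@H](OC(C)=O)C[C@]12C | intermediate
30 | C4 exo-methylene compound | C=C1C[C@@H](O[Si](C(C)C)(C(C)C)C(C)C)C[C@@H]2[C@@](C)(CC[C@@H](C)CC(=O)OC)[C@H](C)[C@@H](OC(C)=O)C[C@]12C | intermediate
31 | C3 allylic alcohol (C3 epimers) | C=C1C(O)[C@@H](O[Si](C(C)C)(C(C)C)C(C)C)C[C@@H]2[C@@](C)(CC[C@@H](C)CC(=O)OC)[C@H](C)[C@@H](OC(C)=O)C[C@]12C | intermediate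
32 | C2,C3-diol (C3 epimers) | C=C1C(O)[C@@H](O)C[C@@H]2[C@@](C)(CC[C@@H](C)CC(=O)OC)[C@H](C)[C@@H](OC(C)=O)C[C@]12C | intermediate
33 | C2,C3-dione | C=C1C(=O)C(=O)C[C@@H]2[C@@](C)(CC[C@@H](C)CC(=O)OC)[C@H](C)[C@@H](OC(C)=O)C[C@]12C | intermediate
34 | CNP0180040.1, methyl 7-acetoxy-2-hydroxy-3-oxo-5,10-cis-cleroda-1,4(18)-dien-15-oate (H-10/C19 cis, C17/C20 cis, C19/C20 trans, 7-OAc cis to C19 and C11, 13R) | C=C1C(=O)C(O)=C[C@@H]2[C@@](C)(CC[C@@H](C)CC(=O)OC)[C@H](C)[C@@H](OC(C)=O)C[C@]12C | target

**Step count and risks**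

Total step count: 19. Longest linear sequence: 14 steps (1 to 34 through steps 1–3 and 9–19; the branch from 6 through steps 4–6 and 9–19 is equally long).

Steps most likely to fail:

1. Step 15 (ring closure). The free enolate may be quenched by proton transfer, may attack the β-branched primary tosylate too slowly, or may eliminate the C2 silyloxy group before it alkylates. Fallback, setting out from 26 and returning at 29: oxidise the primary alcohol with Dess–Martin periodinane to the aldehyde F1. Close ring B by intramolecular Mukaiyama aldol addition of the enol silyl ether to that aldehyde (BF3·OEt2, CH2Cl2, −78 °C), which forms the same C5–C6 bond with the same cis fusion and gives the β-hydroxy ketone F2. Remove the extra C6 hydroxyl by Barton–McCombie deoxygenation through the O-thiocarbonylimidazolide F3 (1,1'-thiocarbonyldiimidazole, DMAP; then Bu3SnH, AIBN, toluene, 80 °C) to reach 29.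

2. Step 12 (olefination). The neopentyl aldehyde unmasked from the lactol may react sluggishly with the bulky β-branched ylide, and lactol reclosure may outrun the olefination. Fallback, setting out from 22 and returning at 26: treat the lactol with the smallest ylide, Ph3P=CH2 (from Ph3PCH3Br and KN(SiMe3)2), and quench with Ac2O to give the vinyl acetate F4. Join the chain by cross-metathesis with methyl (S)-3-methylpent-4-enoate under the second-generation Hoveyda–Grubbs catalyst, RuCl2(=CH–C6H4-2-OiPr)(H2IMes), in CH2Cl2 at 40 °C to give the (E)-alkene F5. Hydrogenation and hydrogenolysis under the conditions of step 13 then give 26.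

3. Step 9 (fragment union). The hindered α-methyl enone may give incomplete conversion, 1,2-addition, loss of the silyl transfer, or poor facial selectivity at C10. Fallback, setting out from 12 and returning at 21: sulfenylate the lactone (LiN(iPr)2; PhSSPh) to the α-phenylthio lactone F6. Add its lithium enolate, a soft sulfur-stabilised donor that favours 1,4-addition, to enone 5 in THF/DMPU and trap with tBuMe2SiOTf to give the enol silyl ether F7. Cleave the C–S bond reductively with lithium naphthalenide (LiC10H8, THF, −78 °C) to regenerate the lactone enolate 20, and methylate it with MeI as in step 10 to give 21.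

**Further compounds**

F1 | step 15 | C6 aldehyde of 26 (enol silyl ether retained) | CC1=C(O[Si](C)(C)C(C)(C)C)C[C@@H](O[Si](C(C)C)(C(C)C)C(C)C)C[C@@H]1[C@@](C)(CC[C@@H](C)CC(=O)OC)[C@H](C)[C@@H](OC(C)=O)C=O
F2 | step 15 | C6-hydroxy cis-decalone (aldol, C6 epimers) | O=C1C[C@@H](O[Si](C(C)C)(C(C)C)C(C)C)C[C@@H]2[C@@](C)(CC[C@@H](C)CC(=O)OC)[C@H](C)[C@@H](OC(C)=O)C(O)[C@]12C
F3 | step 15 | C6 O-thiocarbonylimidazolide of F2 | O=C1C[C@@H](O[Si](C(C)C)(C(C)C)C(C)C)C[C@@H]2[C@@](C)(CC[C@@H](C)CC(=O)OC)[C@H](C)[C@@H](OC(C)=O)C(OC(=S)n3ccnc3)[C@]12C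
F4 | step 12 | C9-vinyl C7-acetate (C11=CH2) | CC1=C(O[Si](C)(C)C(C)(C)C)C[C@@H](O[Si](C(C)C)(C(C)C)C(C)C)C[C@@H]1[C@@](C)(C=C)[C@H](C)[C@@H](OC(C)=O)COCc1ccccc1
F5 | step 12 | (E)-C11=C12 isomer of 25 | CC1=C(O[Si](C)(C)C(C)(C)C)C[C@@H](O[Si](C(C)C)(C(C)C)C(C)C)C[C@@H]1[C@@](C)(/C=C/[C@@H](C)CC(=O)OC)[C@H](C)[C@@H](OC(C)=O)COCc1ccccc1
F6 | step 9 | (4R,5R)-5-[(benzyloxy)methyl]-4-methyl-3-(phenylthio)oxolan-2-one (C3 epimers) | O=C1C(Sc2ccccc2)[C@H](C)[C@H](COCc2ccccc2)O1
F7 | step 9 | α-phenylthio analogue of 19 (C9 epimers) | CC1=C(O[Si](C)(C)C(C)(C)C)C[C@@H](O[Si](C(C)C)(C(C)C)C(C)C)C[C@@H]1C2(Sc3ccccc3)C(=O)O[C@@H](COCc3ccccc3)[C@H]2C
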